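I came to this flask from a neighbour holding a quarter more nucleophile than the charge sought here.

    electrophile + nucleophile → acid set free + target (k1 = 440 M⁻¹ s⁻¹)
    nucleophile + acid set free ⇌ protonated nucleophile, settled at all times (K2 = 2.9 × 10⁶ M⁻¹)
    acid set free + free base ⇌ salt of the base, settled at all times (K3 = 1100 M⁻¹)
    free base + target ⇌ idle adduct, settled at all times (K4 = 880 M⁻¹)
    solid base ⇌ free base, rate k5*(cs5 - [free base]) while solid is left; crystals form when [free base] > cs5 (cs5 = 0.72 mM, k5 = 0.039 s⁻¹)
    target ⇌ isomer of the product (K6 = 21, k6 = 0.017 s⁻¹)

electrophile 1.0 mM; solid base 1.50 equiv; time 30 s

- what is said of target includes idle adduct
- solid base is a solid; its amount is given per volume of the solution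
- the amount of nucleophile is what is sought; it is there from the start
- at the start none of the solid base is in solution
- run time (flask): 30 s

- the equivalents of nucleophile at which the part of the electrophile that has reacted at 30 s is just 80%

- I counted turnovers of the coupling, the first step. With nucleophile at 1.0 mM and free base at its solubility 0.72 mM, I reckoned that each turnover cost 2.00 nucleophile: one as reagent and one as catcher of the acid set free, since 2.9 × 10⁶ M⁻¹ far exceeds 1100 M⁻¹. I call this τ, the toll: nucleophile lost per turnover, the reagent plus the share of the acid that lands on nucleophile and not on free base.
- The nucleophile charge came first. By my hand reckoning, each added equivalent bought 0.500 turnover, so the part asked needed 1.60 equiv, and at that charge nucleophile was the limiting reagent.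
- The run length came second. The pseudo-first-order half-life of nucleophile at the full 1.0 mM of electrophile was 1.58 s, far shorter than 30 s, so I expected a longer run to add little.
- Last came the solid base. By my reckoning, free base at its solubility would compete equally for acid once free nucleophile fell to 2.73 × 10⁻⁴ mM, far below 1.0 mM, so I expected its solubility to matter little before that point.
- The forecast gave 1.59 equiv, not quite my figure, holding that “about two nucleophiles are used per electrophile”.
- The simulation gave 1.57 equiv, which the toll turns into 78.5% reacted, against the 80% asked. In the neighbour flask, the toll gave 98.1% and the flask reached 95.5%. In this flask, a run ten times as long reached 87.4%, a gain of 7.4 percentage points where I had expected little, so the length of the run is a part of the story; removing the low solubility of free base gave 80.5%, so that is not the reason. The main reason the electrophile was not used up in this flask is the tying up of nucleophile with acid set free as protonated nucleophile: without it, the part reacted went from 80.0% to >99.9%.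

All constants were chosen freely.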